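**Retrosynthetic overview**

- Both C–Br bonds are made last by electrophilic substitution of the free phenol. The cyclopropane, the only ring the route builds, is closed just before that by phenol-directed CH2 transfer to a 5-aryl-1,5-dimethylcyclopentene.
- The route rests on one feature of the bicyclo[3.1.0]hexane: the benzylic quaternary carbon C2 (aryl and CH3) is bonded to the methyl-bearing quaternary cyclopropane carbon C1, which is bonded to the cyclopropane CH carbon C5. On the five-membered ring these three are the β carbon, the α carbon and the carbonyl carbon of a cyclopentenone.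
- Key disconnection: the C2–CH3 and C1–CH3 bonds, both formed in one pot by catalytic asymmetric conjugate methylation of 3-(2-methoxy-4-methylphenyl)cyclopent-2-en-1-one and methylation of the enolate. The carbonyl is then converted into the C1=C5 alkene through the more substituted enol triflate.
- The enone comes from an aryl Grignard reagent and 3-ethoxycyclopent-2-en-1-one. The benzene and cyclopentane rings are bought; the three-membered ring is closed in step 6.

Key step: step 2

Assumption: the sense of induction of the copper–phosphoramidite catalyst on this enone is not predicted with certainty. The ligand is defined as the enantiomer that delivers methyl to the Si face of the β carbon; a trial shows which of the two this is.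

**Step 1**
Reactants: 1 2-bromo-5-methylanisole; 2 3-ethoxycyclopent-2-en-1-one
Product: 5 3-(2-methoxy-4-methylphenyl)cyclopent-2-en-1-one, via arylmagnesium bromide 3 (not isolated), via tertiary allylic alkoxide 4 (not isolated)
Conditions: Mg, THF, reflux; then 2, THF, 0 °C → rt; then 2 M HCl, rt
Reagents that add atoms: water, O (carbonyl oxygen of 5); magnesium, [Mg] (stays only in intermediates 3 and 4)
Why: The aryl Grignard reagent adds 1,2 to the vinylogous ester carbonyl, and aqueous acid then hydrolyses the enol ether with loss of water and ethanol and transposition of the carbonyl (Stork–Danheiser sequence) to give the β-aryl enone; no stereocenter is formed.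

**Step 2**
Reactants: 5 3-(2-methoxy-4-methylphenyl)cyclopent-2-en-1-one; 6 trimethylaluminium; 7 iodomethane
Product: 10 (2S,3R)-3-(2-methoxy-4-methylphenyl)-2,3-dimethylcyclopentan-1-one (methyl groups cis), via dimethylaluminium enolate 8 (not isolated), via lithium aluminate enolate 9 (not isolated)
Conditions: Cu(OTf)2 (5 mol%), O,O′-(biphenyl-2,2′-diyl) N,N-bis[1-(naphthalen-2-yl)ethyl]phosphoramidite (10 mol%, as a single enantiomer, whichever gives 3R), AlMe3 (1.4 equiv), Et2O, −30 °C; then MeLi (1.5 equiv), THF, −30 °C; then MeI (5 equiv), DMPU, −30 °C → rt; 1 M HCl, 0 °C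
Reagents that add atoms: trimethylaluminium 6, C[Al](C)C (methyl on C3; Al stays only in 8 and 9); iodomethane 7, CI (methyl on C2); methyllithium, [Li]C (stays only in intermediate 9)
Why: AlMe3 reduces Cu(OTf)2 to a monovalent methylcopper–phosphoramidite species, which forms a π-complex with the aluminium-activated enone, adds oxidatively at the β carbon (C3, cyclopentanone numbering) and reductively eliminates the C3–CH3 bond, leaving only the C1–C2 dimethylaluminium enolate 8. MeLi converts 8 into the more nucleophilic lithium aluminate 9, which iodomethane alkylates at C2 in an SN2 reaction. The closest known reaction type is the copper–phosphoramidite-catalysed asymmetric conjugate addition of trialkylaluminium reagents to β-substituted cyclic enones, with alkylation of the aluminium enolate after activation by an alkyllithium. No ring is closed; two C–C bonds are formed on the existing five-membered ring. C3 is set by the chiral copper complex, which delivers methyl to the Si face of the β carbon (3R), and C2 is set by the substrate, iodomethane approaching anti to the aryl group (2S), a centre that step 3 removes again. The step needs enantiofacial selectivity at C3 and alkylation at C2 rather than at C5 or on oxygen; the first rests on the ligand, the second on the conjugate addition generating only the C1–C2 enolate, which should be alkylated before it equilibrates by proton transfer.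

**Step 3**
Reactants: 10 (2S,3R)-3-(2-methoxy-4-methylphenyl)-2,3-dimethylcyclopentan-1-one
Product: 11 (3R)-3-(2-methoxy-4-methylphenyl)-2,3-dimethylcyclopent-1-en-1-yl trifluoromethanesulfonate
Conditions: Tf2O (1.5 equiv), 2,6-di-tert-butyl-4-methylpyridine (2 equiv), CH2Cl2, 0 °C → rt
Reagents that add atoms: trifluoromethanesulfonic anhydride, O=S(=O)(OS(=O)(=O)C(F)(F)F)C(F)(F)F
Why: Triflic anhydride sulfonylates the ketone oxygen and the hindered pyridine removes a proton from the triflyloxycarbenium ion under equilibrating, Zaitsev-type control, which should favour the tetrasubstituted C1=C2 enol triflate (thermodynamic vinyl triflate formation); the C2 stereocenter is erased and C3 is untouched.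

**Step 4**
Reactants: 11 (3R)-3-(2-methoxy-4-methylphenyl)-2,3-dimethylcyclopent-1-en-1-yl trifluoromethanesulfonate
Product: 12 1-[(1R)-1,2-dimethylcyclopent-2-en-1-yl]-2-methoxy-4-methylbenzene
Conditions: Pd(OAc)2 (5 mol%), PPh3 (10 mol%), HCO2H, Bu3N, DMF, 60 °C
Reagents that add atoms: none
Why: Zerovalent palladium formed from Pd(OAc)2 and PPh3 inserts into the vinyl C–O bond, formate replaces triflate and loses CO2 to give a palladium hydride, and C–H reductive elimination gives the alkene (palladium-catalysed formate reduction of an enol triflate) without touching the quaternary stereocenter or the aryl ether.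

**Step 5**
Reactants: 12 1-[(1R)-1,2-dimethylcyclopent-2-en-1-yl]-2-methoxy-4-methylbenzene
Product: 13 2-[(1R)-1,2-dimethylcyclopent-2-en-1-yl]-5-methylphenol
Conditions: NaSEt (5 equiv), DMF, 140 °C; then sat. aq NH4Cl, 0 °C
Reagents that add atoms: none
Why: Ethanethiolate attacks the O–CH3 carbon in an SN2 reaction (nucleophilic cleavage of an aryl methyl ether), and the basic medium avoids the acid-induced addition of the phenol to the neighbouring alkene.

**Step 6**
Reactants: 13 2-[(1R)-1,2-dimethylcyclopent-2-en-1-yl]-5-methylphenol
Product: 14 2-[(1S,2R,5R)-1,2-dimethylbicyclo[3.1.0]hexan-2-yl]-5-methylphenol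
Conditions: Et2Zn (3 equiv), CH2I2 (4 equiv), toluene, 0 °C → rt; then sat. aq NH4Cl
Reagents that add atoms: diiodomethane, ICI
Why: Diethylzinc deprotonates the phenol, and the resulting aryloxyzinc iodomethyl carbenoid transfers CH2 within the molecule to the alkene face on the side of the aryl group (hydroxyl-directed Simmons–Smith cyclopropanation, Furukawa variant), a concerted syn addition that sets C1 (S) and C5 (R) of the bicycle with the cyclopropane cis to the aryl ring at C2.

**Step 7**
Reactants: 14 2-[(1S,2R,5R)-1,2-dimethylbicyclo[3.1.0]hexan-2-yl]-5-methylphenol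
Product: 15 2,4-dibromo-6-[(1S,2R,5R)-1,2-dimethylbicyclo[3.1.0]hexan-2-yl]-3-methylphenol
Conditions: NBS (2.1 equiv), NaHCO3, MeCN, 0 °C → rt
Reagents that add atoms: N-bromosuccinimide, O=C1CCC(=O)N1Br
Why: Electrophilic aromatic substitution takes place at the two ring positions activated by the hydroxyl group, para (C4 of 14) and ortho (C6 of 14), both also ortho to the ring methyl, while the remaining free position is meta to oxygen; NBS releases succinimide instead of HBr and the bicarbonate buffer protects the acid-labile cyclopropane.

**Compound list**

1 | 2-bromo-5-methylanisole (1-bromo-2-methoxy-4-methylbenzene) | COc1cc(C)ccc1Br | starting material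
2 | 3-ethoxycyclopent-2-en-1-one | CCOC1=CC(=O)CC1 | starting material
3 | (2-methoxy-4-methylphenyl)magnesium bromide | COc1cc(C)ccc1[Mg]Br | intermediate
4 | bromomagnesium 3-ethoxy-1-(2-methoxy-4-methylphenyl)cyclopent-2-en-1-olate (racemic) | CCOC1=CC(O[Mg]Br)(c2ccc(C)cc2OC)CC1 | intermediate
5 | 3-(2-methoxy-4-methylphenyl)cyclopent-2-en-1-one | COc1cc(C)ccc1C1=CC(=O)CC1 | intermediate
6 | trimethylaluminium | C[Al](C)C | starting material
7 | iodomethane | CI | starting material
8 | dimethylaluminium (3R)-3-(2-methoxy-4-methylphenyl)-3-methylcyclopent-1-en-1-olate | COc1cc(C)ccc1[C@]1(C)CCC(O[Al](C)C)=C1 | intermediate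
9 | lithium [(3R)-3-(2-methoxy-4-methylphenyl)-3-methylcyclopent-1-en-1-olato]trimethylaluminate | [Li+].COc1cc(C)ccc1[C@]1(C)CCC(O[Al-](C)(C)C)=C1 | intermediate
10 | (2S,3R)-3-(2-methoxy-4-methylphenyl)-2,3-dimethylcyclopentan-1-one | COc1cc(C)ccc1[C@]1(C)CCC(=O)[C@H]1C | intermediate
11 | (3R)-3-(2-methoxy-4-methylphenyl)-2,3-dimethylcyclopent-1-en-1-yl trifluoromethanesulfonate | COc1cc(C)ccc1[C@]1(C)CCC(OS(=O)(=O)C(F)(F)F)=C1C | intermediate
12 | 1-[(1R)-1,2-dimethylcyclopent-2-en-1-yl]-2-methoxy-4-methylbenzene | COc1cc(C)ccc1[C@]1(C)CCC=C1C | intermediate
13 | 2-[(1R)-1,2-dimethylcyclopent-2-en-1-yl]-5-methylphenol | Cc1ccc([C@]2(C)CCC=C2C)c(O)c1 | intermediate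
14 | 2-[(1S,2R,5R)-1,2-dimethylbicyclo[3.1.0]hexan-2-yl]-5-methylphenol | Cc1ccc([C@]2(C)CC[C@@H]3C[C@@]32C)c(O)c1 | intermediate
15 | 2,4-dibromo-6-[(1S,2R,5R)-1,2-dimethylbicyclo[3.1.0]hexan-2-yl]-3-methylphenol | Cc1c(Br)cc([C@]2(C)CC[C@@H]3C[C@@]32C)c(O)c1Br | target

**Step count**

Total steps: 7. Longest linear sequence: 7 steps (1 → 15).

**Steps most likely to fail**

Step 2. Methyl transfer may be slow at a β carbon whose ortho-substituted aryl group is twisted and crowds both faces, so that enantiofacial control is lost and 1,2-addition competes. During a slow alkylation at the congested C2, proton exchange between ketone and enolate can also move the enolate to C5 and give misplaced or double methylation. The fallback exchanges the roles of the two carbon groups and sets out from 1. Bromine–lithium exchange (n-BuLi, Et2O, −78 °C) gives (2-methoxy-4-methylphenyl)lithium F1, and Me2AlCl converts it into (2-methoxy-4-methylphenyl)dimethylaluminium F2. Cu(OTf)2/phosphoramidite-catalysed conjugate transfer of the aryl group from F2 to commercial 3-methylcyclopent-2-en-1-one (CC1=CC(=O)CC1) then gives the same dimethylaluminium enolate. The route is rejoined at 8, and the MeLi/MeI alkylation follows as in step 2. This is the known asymmetric conjugate addition of aryl(dialkyl)aluminium reagents to 3-methylcycloalkenones, in which aryl is transferred in preference to alkyl; the ligand antipode is chosen so that C3 is again R.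

Step 3. Proton loss may occur from the unhindered C5 methylene instead of the congested C2–H, giving the less substituted enol triflate and from it the wrong alkene regioisomer; cation-type side reactions of the triflyloxycarbenium ion are also possible. The fallback is an anionic route through an isolated, equilibrated enol derivative and sets out from 10. Me3SiCl/Et3N in DMF at 130 °C (equilibrating silylation) should give {[(3R)-3-(2-methoxy-4-methylphenyl)-2,3-dimethylcyclopent-1-en-1-yl]oxy}trimethylsilane F3, which is purified from any C1=C5 isomer. MeLi (THF, 0 °C) cleaves the O–Si bond to give lithium (3R)-3-(2-methoxy-4-methylphenyl)-2,3-dimethylcyclopent-1-en-1-olate F4 without loss of regiochemistry, and PhNTf2 triflates it on oxygen to give 11, where the route is rejoined.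

Step 7. The cyclopropane may be opened by adventitious HBr or by the brominating agent, with capture of the cation by the neighbouring phenol oxygen (closure to a dihydrobenzofuran). Ipso attack and over-oxidation of the very electron-rich ring, or incomplete substitution at the flanked ortho position, are further possibilities. The fallback uses two separate, site-specific brominations and sets out from 14. NBS (1.0 equiv, MeCN, −20 °C) should brominate only the para position to give 4-bromo-2-[(1S,2R,5R)-1,2-dimethylbicyclo[3.1.0]hexan-2-yl]-5-methylphenol F5. The remaining ortho position is then brominated with the tert-butylamine–bromine reagent (Br2, t-BuNH2, toluene, −78 °C), which delivers bromine ortho to the phenol oxygen and binds the HBr as its ammonium salt, giving 15.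

**Further compounds**

F1 | step 2 | (2-methoxy-4-methylphenyl)lithium | [Li]c1ccc(C)cc1OC
F2 | step 2 | (2-methoxy-4-methylphenyl)dimethylaluminium | COc1cc(C)ccc1[Al](C)C
F3 | step 3 | {[(3R)-3-(2-methoxy-4-methylphenyl)-2,3-dimethylcyclopent-1-en-1-yl]oxy}trimethylsilane | COc1cc(C)ccc1[C@]1(C)CCC(O[Si](C)(C)C)=C1C
F4 | step 3 | lithium (3R)-3-(2-methoxy-4-methylphenyl)-2,3-dimethylcyclopent-1-en-1-olate | [Li+].COc1cc(C)ccc1[C@]1(C)CCC([O-])=C1C
F5 | step 7 | 4-bromo-2-[(1S,2R,5R)-1,2-dimethylbicyclo[3.1.0]hexan-2-yl]-5-methylphenol | Cc1cc(O)c([C@]2(C)CC[C@@H]3C[C@@]32C)cc1Br
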